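**Plan**
1. Retrosynthesis: the six benzyl ethers are removed last; ring A is then cut at C3a–C7a, C4–C5 and C6–C7, which opens the dihydrofuran ring as well and leaves diyne 20 and (benzyloxy)ethyne 23.
2. The enabling feature: ring A carries hydrogen only at C5 and C7, so its carbons pair into three alkynes – C7≡C7a bound to O1, C3a≡C4 bearing the styryl arm, C5≡C6 bearing the C6 oxygen – and the first two are already linked by the O1–C2–C3 chain.
3. Diyne 20 is cut further at O1–C7a (O-alkynylation), C4–vinyl (Sonogashira), C3a≡C4 (aldehyde-to-alkyne homologation) and C2–C3 (aldol).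
4. Forward: the aldol joins C2–C3, the acyl carbon is extended to the enyne, the ethynyl ether is attached, and one cyclotrimerisation closes the dihydrofuran ring and ring A together.
5. Stereochemistry: C2 (S) and C3 (S) both come from the (4S)-4-benzyloxazolidinone-controlled magnesium-catalysed anti-aldol and are untouched afterwards; the E-alkene comes from (E)-4-(benzyloxy)cinnamic acid.
6. Phenols travel as benzyl ethers (and C6–O arrives as a benzyl ether), because a 2-aryl-2,3-dihydrobenzofuran carrying a stilbene is unlikely to survive hard demethylation.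

Key step: step 14

Remark: the target SMILES is read as the (2S,3S)-trans-dihydrobenzofuran; alkynyl ethers 20 and 23 are assumed to be kept as cold solutions and used the same day, since benzylic alkynyl ethers rearrange on warming.

**Route**

Step 1
Reactants: 1 methyl (3,5-dihydroxyphenyl)acetate
Product: 3 [3,5-bis(benzyloxy)phenyl]acetic acid, via methyl [3,5-bis(benzyloxy)phenyl]acetate 2 (not isolated)
Conditions: BnBr, K2CO3, DMF, 60 °C; then NaOH, MeOH–H2O, 60 °C; HCl work-up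
Reagents that add atoms: benzyl bromide BrCc1ccccc1; sodium hydroxide [Na+].[OH-]
Why: Williamson etherification of both phenols followed by ester saponification is routine and delivers the acid for acylation.

Step 2
Reactants: 3 [3,5-bis(benzyloxy)phenyl]acetic acid; 4 (4S)-4-benzyl-1,3-oxazolidin-2-one
Product: 6 (4S)-4-benzyl-3-{[3,5-bis(benzyloxy)phenyl]acetyl}-1,3-oxazolidin-2-one, via mixed pivalic anhydride 5 (not isolated)
Conditions: PivCl, Et3N, THF, −20 °C; then 4, LiCl, −20 °C → rt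
Reagents that add atoms: none
Why: N-acylation of the oxazolidinone through the mixed anhydride with LiCl/Et3N activation is a standard entry to arylacetyl imides and avoids a ketene-prone acid chloride.

Step 3
Reactants: 6 (4S)-4-benzyl-3-{[3,5-bis(benzyloxy)phenyl]acetyl}-1,3-oxazolidin-2-one; 7 3,4-bis(benzyloxy)benzaldehyde
Product: 9 (4S)-4-benzyl-3-{(2R,3S)-3-[3,4-bis(benzyloxy)phenyl]-2-[3,5-bis(benzyloxy)phenyl]-3-hydroxypropanoyl}-1,3-oxazolidin-2-one, via aldol trimethylsilyl ether 8 (not isolated)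
Conditions: MgCl2 (0.2 equiv), Et3N, TMSCl, EtOAc, 23 °C; then 10% aq. citric acid–THF, 0 °C
Reagents that add atoms: none
Why: In this Evans magnesium-catalysed anti-aldol reaction, soft enolisation gives the chelated Z-enolate, which should add to the non-enolisable aldehyde through a boat transition state on the face away from the auxiliary benzyl group, setting the acyl C2 (R) and C3 (S) centres anti to each other while silylation of the aldolate blocks retro-aldol.

Step 4
Reactants: 9 (4S)-4-benzyl-3-{(2R,3S)-3-[3,4-bis(benzyloxy)phenyl]-2-[3,5-bis(benzyloxy)phenyl]-3-hydroxypropanoyl}-1,3-oxazolidin-2-one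
Product: 10 (4S)-4-benzyl-3-{(2R,3S)-3-[3,4-bis(benzyloxy)phenyl]-2-[3,5-bis(benzyloxy)phenyl]-3-[(tert-butyldimethylsilyl)oxy]propanoyl}-1,3-oxazolidin-2-one
Conditions: TBSOTf, 2,6-lutidine, CH2Cl2, −78 → 0 °C
Reagents that add atoms: tert-butyldimethylsilyl trifluoromethanesulfonate CC(C)(C)[Si](C)(C)OS(=O)(=O)C(F)(F)F
Why: Silyl ether protection of the benzylic alcohol with the silyl triflate prevents retro-aldol and β-elimination in the steps that follow.

Step 5
Reactants: 10 (4S)-4-benzyl-3-{(2R,3S)-3-[3,4-bis(benzyloxy)phenyl]-2-[3,5-bis(benzyloxy)phenyl]-3-[(tert-butyldimethylsilyl)oxy]propanoyl}-1,3-oxazolidin-2-one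
Product: 11 (2S,3S)-3-[3,4-bis(benzyloxy)phenyl]-2-[3,5-bis(benzyloxy)phenyl]-3-[(tert-butyldimethylsilyl)oxy]propan-1-ol
Conditions: LiBH4, MeOH (1 equiv), THF, 0 °C
Reagents that add atoms: none
Why: Reductive cleavage of the N-acyloxazolidinone with LiBH4 releases the primary alcohol and the auxiliary without enolising the α-aryl centre.

Step 6
Reactants: 11 (2S,3S)-3-[3,4-bis(benzyloxy)phenyl]-2-[3,5-bis(benzyloxy)phenyl]-3-[(tert-butyldimethylsilyl)oxy]propan-1-ol
Product: 12 (2R,3S)-3-[3,4-bis(benzyloxy)phenyl]-2-[3,5-bis(benzyloxy)phenyl]-3-[(tert-butyldimethylsilyl)oxy]propanal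
Conditions: Dess–Martin periodinane, CH2Cl2, 0 °C; used crude at once
Reagents that add atoms: none
Why: Dess–Martin oxidation needs no amine base, so the α-aryl aldehyde should form without epimerisation provided it is not chromatographed.

Step 7
Reactants: 12 (2R,3S)-3-[3,4-bis(benzyloxy)phenyl]-2-[3,5-bis(benzyloxy)phenyl]-3-[(tert-butyldimethylsilyl)oxy]propanal
Product: 13 {[(1S,2R)-1-[3,4-bis(benzyloxy)phenyl]-2-[3,5-bis(benzyloxy)phenyl]-4,4-dibromobut-3-en-1-yl]oxy}(tert-butyl)dimethylsilane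
Conditions: CBr4, PPh3 (ylide preformed), CH2Cl2, 0 °C
Reagents that add atoms: carbon tetrabromide BrC(Br)(Br)Br
Why: Ramirez dibromoolefination, the first stage of the Corey–Fuchs sequence, is fast and base-free at 0 °C and should therefore preserve the α-aryl centre and the β-silyloxy group.

Step 8
Reactants: 13 {[(1S,2R)-1-[3,4-bis(benzyloxy)phenyl]-2-[3,5-bis(benzyloxy)phenyl]-4,4-dibromobut-3-en-1-yl]oxy}(tert-butyl)dimethylsilane
Product: 14 {[(1S,2R)-1-[3,4-bis(benzyloxy)phenyl]-2-[3,5-bis(benzyloxy)phenyl]but-3-yn-1-yl]oxy}(tert-butyl)dimethylsilane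
Conditions: n-BuLi (2.2 equiv), THF, −78 °C; H2O quench
Reagents that add atoms: none
Why: Bromine–lithium exchange and Fritsch–Buttenberg–Wiechell rearrangement, the second stage of the Corey–Fuchs sequence, give the acetylide at −78 °C, where deprotonation of the benzylic propargylic C–H should not compete.

Step 9
Reactants: 15 (E)-4-(benzyloxy)cinnamic acid
Product: 16 1-(benzyloxy)-4-[(E)-2-bromoethenyl]benzene
Conditions: NBS, LiOAc (0.1 equiv), MeCN–H2O, rt
Reagents that add atoms: N-bromosuccinimide O=C1CCC(=O)N1Br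
Why: Hunsdiecker-type bromodecarboxylation of electron-rich cinnamic acids with NBS and a catalytic carboxylate base is known to give the (E)-β-bromostyrene.

Step 10
Reactants: 14 {[(1S,2R)-1-[3,4-bis(benzyloxy)phenyl]-2-[3,5-bis(benzyloxy)phenyl]but-3-yn-1-yl]oxy}(tert-butyl)dimethylsilane; 16 1-(benzyloxy)-4-[(E)-2-bromoethenyl]benzene
Product: 17 {[(1S,2S,5E)-1-[3,4-bis(benzyloxy)phenyl]-2-[3,5-bis(benzyloxy)phenyl]-6-[4-(benzyloxy)phenyl]hex-5-en-3-yn-1-yl]oxy}(tert-butyl)dimethylsilane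
Conditions: PdCl2(PPh3)2 (cat.), CuI (cat.), Et3N, THF, 40 °C
Reagents that add atoms: none
Why: Sonogashira coupling of a terminal alkyne with an (E)-alkenyl bromide retains the alkene geometry, and the amine is too weak a base to disturb the propargylic centre (the descriptor changes from R to S only because the alkynyl group now outranks the aryl group).

Step 11
Reactants: 17 {[(1S,2S,5E)-1-[3,4-bis(benzyloxy)phenyl]-2-[3,5-bis(benzyloxy)phenyl]-6-[4-(benzyloxy)phenyl]hex-5-en-3-yn-1-yl]oxy}(tert-butyl)dimethylsilane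
Product: 18 (1S,2S,5E)-1-[3,4-bis(benzyloxy)phenyl]-2-[3,5-bis(benzyloxy)phenyl]-6-[4-(benzyloxy)phenyl]hex-5-en-3-yn-1-ol
Conditions: TBAF, THF, 0 °C
Reagents that add atoms: none
Why: Fluoride-mediated silyl ether cleavage is selective in the presence of benzyl ethers and the enyne.

Step 12
Reactants: 18 (1S,2S,5E)-1-[3,4-bis(benzyloxy)phenyl]-2-[3,5-bis(benzyloxy)phenyl]-6-[4-(benzyloxy)phenyl]hex-5-en-3-yn-1-ol
Product: 20 (1S,2S,5E)-1-[3,4-bis(benzyloxy)phenyl]-2-[3,5-bis(benzyloxy)phenyl]-6-[4-(benzyloxy)phenyl]-1-(ethynyloxy)hex-5-en-3-yne, via (E)-1,2-dichlorovinyl ether 19 (not isolated)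
Conditions: KH (1.2 equiv), THF, 0 °C; Cl2C=CHCl, −50 °C → rt; then n-BuLi (2.4 equiv), −78 → −40 °C; MeOH, −78 °C; kept cold
Reagents that add atoms: trichloroethylene ClC=C(Cl)Cl
Why: O-alkynylation by way of the dichlorovinyl ether is established for secondary and benzylic alcohols, the alkoxide adding to dichloroacetylene formed in the flask and n-BuLi then effecting elimination and chlorine–lithium exchange to the alkynyl ether that is protonated.

Step 13
Reactants: 21 benzyl alcohol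
Product: 23 (benzyloxy)ethyne, via benzyl (E)-1,2-dichlorovinyl ether 22 (not isolated)
Conditions: KH, THF, 0 °C; Cl2C=CHCl, −50 °C → rt; then n-BuLi (2.4 equiv), −78 → −40 °C; MeOH, −78 °C; used as a cold toluene solution
Reagents that add atoms: trichloroethylene ClC=C(Cl)Cl
Why: The same alkoxide addition–elimination route to alkynyl ethers applies to a primary benzylic alcohol and supplies the C5–C6 unit with an oxygen substituent that is removable under the final conditions.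

Step 14
Reactants: 20 (1S,2S,5E)-1-[3,4-bis(benzyloxy)phenyl]-2-[3,5-bis(benzyloxy)phenyl]-6-[4-(benzyloxy)phenyl]-1-(ethynyloxy)hex-5-en-3-yne; 23 (benzyloxy)ethyne
Product: 24 (2S,3S)-6-(benzyloxy)-2-[3,4-bis(benzyloxy)phenyl]-3-[3,5-bis(benzyloxy)phenyl]-4-{(E)-2-[4-(benzyloxy)phenyl]ethenyl}-2,3-dihydro-1-benzofuran
Conditions: RhCl(PPh3)3 (5 mol%), 23 (4 equiv), toluene, 20 °C, slow addition of 20
Reagents that add atoms: none
Why: After loss of a phosphine, monovalent rhodium couples the two tethered alkynes of 20 oxidatively to a trivalent rhodacyclopentadiene, forming C3a–C7a; insertion of 23 and reductive elimination then form C4–C5 and C6–C7 and return monovalent rhodium. The closest known reaction type is the RhCl(PPh3)3-catalysed crossed [2+2+2] cycloaddition of 1,6-diynes with terminal alkynes, in particular of nitrogen-tethered ynamide diynes that give 4,6-disubstituted indolines near room temperature. The dihydrofuran ring closes in the oxidative cyclisation, a five-membered ring being dictated by the three-atom O1–C2–C3 tether, and ring A closes in the insertion–reductive elimination as a formal [2+2+2] cycloaddition. No stereocentre is formed; C2 and C3 sit on the tether, are not engaged by the catalyst and keep the (2S,3S) anti arrangement set in step 3. The step needs regiocontrol (the benzyloxy-bearing carbon of 23 must bond to C7 and not to C4), which the bulky styryl group on C4 against the unsubstituted C7 terminus should enforce in the meta sense seen with terminally substituted diynes. It also needs chemoselectivity for the alkynes over the styryl alkene and over self-trimerisation of 23, which the tethered pair, slow addition of 20 and a temperature at which the benzylic alkynyl ethers do not rearrange should secure.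

Step 15
Reactants: 24 (2S,3S)-6-(benzyloxy)-2-[3,4-bis(benzyloxy)phenyl]-3-[3,5-bis(benzyloxy)phenyl]-4-{(E)-2-[4-(benzyloxy)phenyl]ethenyl}-2,3-dihydro-1-benzofuran
Product: 25 scirpusin A, (2S,3S)-2-(3,4-dihydroxyphenyl)-3-(3,5-dihydroxyphenyl)-4-[(E)-2-(4-hydroxyphenyl)ethenyl]-2,3-dihydro-1-benzofuran-6-ol
Conditions: BCl3 (18 equiv), C6HMe5 (18 equiv), CH2Cl2, −78 °C; MeOH, −78 °C
Reagents that add atoms: none
Why: Lewis acid debenzylation with BCl3 and pentamethylbenzene as a non-basic benzyl cation scavenger runs at −78 °C and leaves alkenes alone, so the acid-sensitive trans-dihydrobenzofuran and stilbene should survive.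

**Compound list**
1 | methyl (3,5-dihydroxyphenyl)acetate | COC(=O)Cc1cc(O)cc(O)c1 | starting material
2 | methyl [3,5-bis(benzyloxy)phenyl]acetate | COC(=O)Cc1cc(OCc2ccccc2)cc(OCc2ccccc2)c1 | intermediate
3 | [3,5-bis(benzyloxy)phenyl]acetic acid | OC(=O)Cc1cc(OCc2ccccc2)cc(OCc2ccccc2)c1 | intermediate
4 | (4S)-4-benzyl-1,3-oxazolidin-2-one | O=C1OC[C@H](Cc2ccccc2)N1 | starting material
5 | [3,5-bis(benzyloxy)phenyl]acetic pivalic anhydride | CC(C)(C)C(=O)OC(=O)Cc1cc(OCc2ccccc2)cc(OCc2ccccc2)c1 | intermediate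
6 | (4S)-4-benzyl-3-{[3,5-bis(benzyloxy)phenyl]acetyl}-1,3-oxazolidin-2-one | O=C1OC[C@H](Cc2ccccc2)N1C(=O)Cc1cc(OCc2ccccc2)cc(OCc2ccccc2)c1 | intermediate
7 | 3,4-bis(benzyloxy)benzaldehyde | O=Cc1ccc(OCc2ccccc2)c(OCc2ccccc2)c1 | starting material
8 | (4S)-4-benzyl-3-{(2R,3S)-3-[3,4-bis(benzyloxy)phenyl]-2-[3,5-bis(benzyloxy)phenyl]-3-[(trimethylsilyl)oxy]propanoyl}-1,3-oxazolidin-2-one | O=C1OC[C@H](Cc2ccccc2)N1C(=O)[C@H](c1cc(OCc2ccccc2)cc(OCc2ccccc2)c1)[C@H](O[Si](C)(C)C)c1ccc(OCc2ccccc2)c(OCc2ccccc2)c1 | intermediate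
9 | (4S)-4-benzyl-3-{(2R,3S)-3-[3,4-bis(benzyloxy)phenyl]-2-[3,5-bis(benzyloxy)phenyl]-3-hydroxypropanoyl}-1,3-oxazolidin-2-one | O=C1OC[C@H](Cc2ccccc2)N1C(=O)[C@H](c1cc(OCc2ccccc2)cc(OCc2ccccc2)c1)[C@H](O)c1ccc(OCc2ccccc2)c(OCc2ccccc2)c1 | intermediate
10 | (4S)-4-benzyl-3-{(2R,3S)-3-[3,4-bis(benzyloxy)phenyl]-2-[3,5-bis(benzyloxy)phenyl]-3-[(tert-butyldimethylsilyl)oxy]propanoyl}-1,3-oxazolidin-2-one | O=C1OC[C@H](Cc2ccccc2)N1C(=O)[C@H](c1cc(OCc2ccccc2)cc(OCc2ccccc2)c1)[C@H](O[Si](C)(C)C(C)(C)C)c1ccc(OCc2ccccc2)c(OCc2ccccc2)c1 | intermediate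
11 | (2S,3S)-3-[3,4-bis(benzyloxy)phenyl]-2-[3,5-bis(benzyloxy)phenyl]-3-[(tert-butyldimethylsilyl)oxy]propan-1-ol | OC[C@H](c1cc(OCc2ccccc2)cc(OCc2ccccc2)c1)[C@H](O[Si](C)(C)C(C)(C)C)c1ccc(OCc2ccccc2)c(OCc2ccccc2)c1 | intermediate
12 | (2R,3S)-3-[3,4-bis(benzyloxy)phenyl]-2-[3,5-bis(benzyloxy)phenyl]-3-[(tert-butyldimethylsilyl)oxy]propanal | O=C[C@H](c1cc(OCc2ccccc2)cc(OCc2ccccc2)c1)[C@H](O[Si](C)(C)C(C)(C)C)c1ccc(OCc2ccccc2)c(OCc2ccccc2)c1 | intermediate
13 | {[(1S,2R)-1-[3,4-bis(benzyloxy)phenyl]-2-[3,5-bis(benzyloxy)phenyl]-4,4-dibromobut-3-en-1-yl]oxy}(tert-butyl)dimethylsilane | BrC(Br)=C[C@H](c1cc(OCc2ccccc2)cc(OCc2ccccc2)c1)[C@H](O[Si](C)(C)C(C)(C)C)c1ccc(OCc2ccccc2)c(OCc2ccccc2)c1 | intermediate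
14 | {[(1S,2R)-1-[3,4-bis(benzyloxy)phenyl]-2-[3,5-bis(benzyloxy)phenyl]but-3-yn-1-yl]oxy}(tert-butyl)dimethylsilane | C#C[C@H](c1cc(OCc2ccccc2)cc(OCc2ccccc2)c1)[C@H](O[Si](C)(C)C(C)(C)C)c1ccc(OCc2ccccc2)c(OCc2ccccc2)c1 | intermediate
15 | (E)-4-(benzyloxy)cinnamic acid | OC(=O)/C=C/c1ccc(OCc2ccccc2)cc1 | starting material
16 | 1-(benzyloxy)-4-[(E)-2-bromoethenyl]benzene | Br/C=C/c1ccc(OCc2ccccc2)cc1 | intermediate
17 | {[(1S,2S,5E)-1-[3,4-bis(benzyloxy)phenyl]-2-[3,5-bis(benzyloxy)phenyl]-6-[4-(benzyloxy)phenyl]hex-5-en-3-yn-1-yl]oxy}(tert-butyl)dimethylsilane | c1ccc(COc2ccc(/C=C/C#C[C@H](c3cc(OCc4ccccc4)cc(OCc4ccccc4)c3)[C@H](O[Si](C)(C)C(C)(C)C)c3ccc(OCc4ccccc4)c(OCc4ccccc4)c3)cc2)cc1 | intermediate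
18 | (1S,2S,5E)-1-[3,4-bis(benzyloxy)phenyl]-2-[3,5-bis(benzyloxy)phenyl]-6-[4-(benzyloxy)phenyl]hex-5-en-3-yn-1-ol | c1ccc(COc2ccc(/C=C/C#C[C@H](c3cc(OCc4ccccc4)cc(OCc4ccccc4)c3)[C@H](O)c3ccc(OCc4ccccc4)c(OCc4ccccc4)c3)cc2)cc1 | intermediate
19 | (1S,2S,5E)-1-[3,4-bis(benzyloxy)phenyl]-2-[3,5-bis(benzyloxy)phenyl]-6-[4-(benzyloxy)phenyl]-1-{[(E)-1,2-dichloroethenyl]oxy}hex-5-en-3-yne | c1ccc(COc2ccc(/C=C/C#C[C@H](c3cc(OCc4ccccc4)cc(OCc4ccccc4)c3)[C@H](O/C(Cl)=C\Cl)c3ccc(OCc4ccccc4)c(OCc4ccccc4)c3)cc2)cc1 | intermediate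
20 | (1S,2S,5E)-1-[3,4-bis(benzyloxy)phenyl]-2-[3,5-bis(benzyloxy)phenyl]-6-[4-(benzyloxy)phenyl]-1-(ethynyloxy)hex-5-en-3-yne | c1ccc(COc2ccc(/C=C/C#C[C@H](c3cc(OCc4ccccc4)cc(OCc4ccccc4)c3)[C@H](OC#C)c3ccc(OCc4ccccc4)c(OCc4ccccc4)c3)cc2)cc1 | intermediate
21 | benzyl alcohol | OCc1ccccc1 | starting material
22 | benzyl (E)-1,2-dichloroethenyl ether | Cl/C=C(/Cl)OCc1ccccc1 | intermediate
23 | (benzyloxy)ethyne | C#COCc1ccccc1 | intermediate
24 | (2S,3S)-6-(benzyloxy)-2-[3,4-bis(benzyloxy)phenyl]-3-[3,5-bis(benzyloxy)phenyl]-4-{(E)-2-[4-(benzyloxy)phenyl]ethenyl}-2,3-dihydro-1-benzofuran | c1ccc(COc2ccc(/C=C/c3cc(OCc4ccccc4)cc4c3[C@H](c3cc(OCc5ccccc5)cc(OCc5ccccc5)c3)[C@@H](c3ccc(OCc5ccccc5)c(OCc5ccccc5)c3)O4)cc2)cc1 | intermediate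
25 | scirpusin A, (2S,3S)-2-(3,4-dihydroxyphenyl)-3-(3,5-dihydroxyphenyl)-4-[(E)-2-(4-hydroxyphenyl)ethenyl]-2,3-dihydro-1-benzofuran-6-ol | Oc1ccc(/C=C/c2cc(O)cc3c2[C@H](c2cc(O)cc(O)c2)[C@@H](c2ccc(O)c(O)c2)O3)cc1 | target

**Count**
Total steps: 15. Longest linear sequence: 13 steps (steps 1–8, 10–12, 14 and 15, from compound 1).

**Steps most likely to fail**

Step 14. The insertion of the electron-rich alkoxyalkyne may lose regiocontrol, and 23 may be consumed by self-oligomerisation, leaving the rhodacycle from 20 to dimerise. The fallback sets out from 20 and introduces the C6 oxygen by oxidising a carbon–boron bond instead of carrying it in on the alkyne. Cyclotrimerisation of 20 with 2-ethynyl-4,4,5,5-tetramethyl-1,3,2-dioxaborolane (RhCl(PPh3)3, toluene, 20–40 °C) should give the 6-boryl dihydrobenzofuran F1, in which the bulkier and less self-reactive boryl alkyne is expected to be placed by sterics alone. Oxidation with NaBO3·4H2O in THF–H2O should then give the 6-hydroxy pentabenzyl ether F2, and debenzylation under the conditions of step 15 rejoins the route at 25.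

Step 12. KH and excess n-BuLi may shift the propargylic, benzylic C–H (propargyl–allenyl isomerisation or epimerisation at the future C3), and the potassium alkoxide may fragment. The fallback sets out from 18 and avoids the free alkoxide altogether. Formylation (formic acetic anhydride, pyridine, 0 °C) should give the formate F3, and dichloromethylenation of the formate carbonyl (PPh3, CCl4, THF, 60 °C) the 2,2-dichlorovinyl ether F4. A short treatment with n-BuLi (2.2 equiv, THF, −78 °C, MeOH quench) then rejoins the route at 20.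

Step 15. The Lewis acid may ionise the C2–O1 bond, acid may drive cyclisation of the stilbene onto the resorcinol ring while the free hexaphenol is concentrated, and the catechol may oxidise in air during purification. The fallback sets out from 24 and isolates the product in protected form. After debenzylation at −78 °C and the cold MeOH quench, volatiles are removed and the crude phenol is acetylated without purification (Ac2O, pyridine, DMAP) to scirpusin A hexaacetate F5, which is purified at that stage. Mild methanolysis (K2CO3 cat., MeOH, 0 °C, argon) then rejoins the route at 25.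

**Further compounds**
F1 | step 14 | (2S,3S)-2-[3,4-bis(benzyloxy)phenyl]-3-[3,5-bis(benzyloxy)phenyl]-4-{(E)-2-[4-(benzyloxy)phenyl]ethenyl}-6-(4,4,5,5-tetramethyl-1,3,2-dioxaborolan-2-yl)-2,3-dihydro-1-benzofuran | c1ccc(COc2ccc(/C=C/c3cc(B4OC(C)(C)C(C)(C)O4)cc4c3[C@H](c3cc(OCc5ccccc5)cc(OCc5ccccc5)c3)[C@@H](c3ccc(OCc5ccccc5)c(OCc5ccccc5)c3)O4)cc2)cc1
F2 | step 14 | (2S,3S)-2-[3,4-bis(benzyloxy)phenyl]-3-[3,5-bis(benzyloxy)phenyl]-4-{(E)-2-[4-(benzyloxy)phenyl]ethenyl}-2,3-dihydro-1-benzofuran-6-ol | c1ccc(COc2ccc(/C=C/c3cc(O)cc4c3[C@H](c3cc(OCc5ccccc5)cc(OCc5ccccc5)c3)[C@@H](c3ccc(OCc5ccccc5)c(OCc5ccccc5)c3)O4)cc2)cc1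
F3 | step 12 | (1S,2S,5E)-1-[3,4-bis(benzyloxy)phenyl]-2-[3,5-bis(benzyloxy)phenyl]-6-[4-(benzyloxy)phenyl]hex-5-en-3-yn-1-yl formate | c1ccc(COc2ccc(/C=C/C#C[C@H](c3cc(OCc4ccccc4)cc(OCc4ccccc4)c3)[C@H](OC=O)c3ccc(OCc4ccccc4)c(OCc4ccccc4)c3)cc2)cc1
F4 | step 12 | (1S,2S,5E)-1-[3,4-bis(benzyloxy)phenyl]-2-[3,5-bis(benzyloxy)phenyl]-6-[4-(benzyloxy)phenyl]-1-[(2,2-dichloroethenyl)oxy]hex-5-en-3-yne | c1ccc(COc2ccc(/C=C/C#C[C@H](c3cc(OCc4ccccc4)cc(OCc4ccccc4)c3)[C@H](OC=C(Cl)Cl)c3ccc(OCc4ccccc4)c(OCc4ccccc4)c3)cc2)cc1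
F5 | step 15 | scirpusin A hexaacetate, (2S,3S)-6-acetoxy-2-(3,4-diacetoxyphenyl)-3-(3,5-diacetoxyphenyl)-4-[(E)-2-(4-acetoxyphenyl)ethenyl]-2,3-dihydro-1-benzofuran | CC(=O)Oc1ccc(/C=C/c2cc(OC(C)=O)cc3c2[C@H](c2cc(OC(C)=O)cc(OC(C)=O)c2)[C@@H](c2ccc(OC(C)=O)c(OC(C)=O)c2)O3)cc1
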